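**Plan**

- Retrosynthesis: the free O3–H is first masked as a methoxymethyl acetal, then the C2–O bond of the catechol is cut back to C2–H. The acetal O–CH2 bond and the ester O–C(alkyl) bond are cut last, which leads to 3-hydroxybenzoic acid, octadecyl bromide and chloromethyl methyl ether.
- Forward: the C18 chain is joined first by carboxylate O-alkylation, the phenol is capped, the C2 oxygen is installed by magnesiation, borylation and oxidation in one flask, and the acetal is hydrolysed. The benzene ring is bought and no ring is formed.
- Enabling feature: on the single benzene ring, C2 lies between C1 (ester) and C3 (acetal oxygen). Its C–H bond is therefore the most acidic of the ring and can be reached by a base bound to either neighbour.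
- Stereochemistry: the target has no stereocentre and no stereogenic double bond; only regiochemistry (C2 against C4 and C6) has to be controlled.

Key step: step 3

Remark: ring atoms are numbered from the ester-bearing carbon (C1) through the two oxygen-bearing carbons (C2, C3); the waxy C18 esters are assumed to stay dissolved in THF at 0 °C at about 0.2 M.

**Route**

Step 1
Reactants: 1 3-hydroxybenzoic acid; 2 octadecyl bromide (1-bromooctadecane)
Product: 3 octadecyl 3-hydroxybenzoate
Conditions: KHCO3 (1.2 equiv), KI (cat.), DMF, 70 °C
Reagents that add atoms: none
Why: Bicarbonate deprotonates only the carboxylic acid and not the far less acidic phenol, so the carboxylate should displace bromide from the primary bromide in an SN2 carboxylate O-alkylation that leaves the phenol free.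

Step 2
Reactants: 3 octadecyl 3-hydroxybenzoate; 4 chloromethyl methyl ether
Product: 5 octadecyl 3-(methoxymethoxy)benzoate
Conditions: iPr2NEt, CH2Cl2, 0 → 25 °C
Reagents that add atoms: none
Why: Williamson-type O-alkylation of the phenol by the highly electrophilic α-chloro ether under a tertiary amine base is the standard formation of a methoxymethyl ether, and the ester is inert to it.

Step 3
Reactants: 5 octadecyl 3-(methoxymethoxy)benzoate
Product: 8 octadecyl 2-hydroxy-3-(methoxymethoxy)benzoate, via C2-arylmagnesium chloride 6 (not isolated), via C2-aryl dimethyl boronate 7 (not isolated)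
Conditions: TMPMgCl·LiCl (1.3 equiv), THF, 0 → 25 °C (I2 quench of aliquots as monitor); B(OMe)3 (2 equiv), 0 °C; AcOH, 30% aq. H2O2, 0 → 25 °C
Reagents that add atoms: hydrogen peroxide, OO (the C2 oxygen of 8); trimethyl borate, COB(OC)OC (the B(OCH3)2 group of 7, lost again); TMPMgCl·LiCl, CC1(C)CCCC(C)(C)N1[Mg]Cl.[Li+].[Cl-] (the MgCl of 6, lost again)
Why: This is a directed ortho-metalation in which the magnesium amide, bound to the ester carbonyl and to the acetal oxygens, removes the C2 proton, the only ring hydrogen acidified by both neighbours, to give arylmagnesium 6. B(OMe)3 takes over the aryl group to give boronate 7; hydroperoxide then adds to boron and the aryl group shifts from boron to oxygen, so the C2–metal bond becomes the C2–O bond at the same carbon and hydrolysis releases phenol 8. The closest known reaction types are the magnesiation of functionalised alkyl benzoates with hindered TMP-magnesium amides and the borate-trapping and peroxide-oxidation sequence that converts ortho-metalated arenes into phenols. No ring is closed and no stereocentre is formed. Two selectivities are needed: C2 over C4 and C6, secured by the 1,3-relationship of ester and OCH2OCH3 that makes C2 both the most acidic and the doubly chelated site; and deprotonation over acyl attack, secured by the hindered, non-nucleophilic amide and the covalent, doubly ortho-flanked C–Mg bond, which tolerates a primary alkyl ester at 0–25 °C. Working at 0–25 °C keeps the C18 ester in solution, and the acetic-acid-buffered oxidation spares both ester and acetal.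

Step 4
Reactants: 8 octadecyl 2-hydroxy-3-(methoxymethoxy)benzoate
Product: 9 gentiside E (octadecyl 2,3-dihydroxybenzoate)
Conditions: aq. HCl (to about 0.5 M), iPrOH/THF, 25–40 °C
Reagents that add atoms: none
Why: Acid-catalysed acetal hydrolysis should expel the phenol from the protonated methoxymethyl ether, while the hindered secondary alcohol cosolvent and the hydrogen-bonded salicylate-type ester disfavour ester exchange.

**Compound list**

1 | 3-hydroxybenzoic acid | O=C(O)c1cccc(O)c1 | starting material
2 | octadecyl bromide (1-bromooctadecane) | CCCCCCCCCCCCCCCCCCBr | starting material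
3 | octadecyl 3-hydroxybenzoate | CCCCCCCCCCCCCCCCCCOC(=O)c1cccc(O)c1 | intermediate
4 | chloromethyl methyl ether | COCCl | starting material
5 | octadecyl 3-(methoxymethoxy)benzoate | CCCCCCCCCCCCCCCCCCOC(=O)c1cccc(OCOC)c1 | intermediate
6 | octadecyl 2-(chloromagnesio)-3-(methoxymethoxy)benzoate | CCCCCCCCCCCCCCCCCCOC(=O)c1cccc(OCOC)c1[Mg]Cl | intermediate
7 | octadecyl 2-(dimethoxyboryl)-3-(methoxymethoxy)benzoate | CCCCCCCCCCCCCCCCCCOC(=O)c1cccc(OCOC)c1B(OC)OC | intermediate
8 | octadecyl 2-hydroxy-3-(methoxymethoxy)benzoate | CCCCCCCCCCCCCCCCCCOC(=O)c1cccc(OCOC)c1O | intermediate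
9 | gentiside E (octadecyl 2,3-dihydroxybenzoate) | CCCCCCCCCCCCCCCCCCOC(=O)c1cccc(O)c1O | target

**Step count**

Total steps: 4. Longest linear sequence: 4 steps, from 1 to 9.

**Steps most likely to fail, with fallbacks**

Step 3. The magnesiation at C2 may be slow or incomplete, the amide or the arylmagnesium may attack the primary ester, or the doubly ortho-flanked boronate may lose boron by protonation before it is oxidised. The fallback takes the electrophilic ester out of the metalation stage: the free acid is metalated and the chain is attached afterwards. It sets out from 1. Two equivalents of 4 with iPr2NEt in CH2Cl2 should give methoxymethyl 3-(methoxymethoxy)benzoate F1, and LiOH in THF/H2O should cleave its acetal ester selectively to 3-(methoxymethoxy)benzoic acid F2. Excess LiTMP in THF (−78 → 0 °C) is expected to form the lithium carboxylate and lithiate C2 between carboxylate and acetal, as is known for 3-methoxybenzoic acid, to give lithium 2-lithio-3-(methoxymethoxy)benzoate F3. B(OMe)3 should convert this into lithium 2-(dimethoxyboryl)-3-(methoxymethoxy)benzoate F4, and AcOH with 30% aq. H2O2 into 2-hydroxy-3-(methoxymethoxy)benzoic acid F5. Carboxylate alkylation of F5 with 2 (KHCO3, DMF, 70 °C) rejoins the route at 8.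

Step 1. The phenol may be alkylated alongside the carboxylate, or the SN2 displacement on the waxy bromide may stall. The fallback replaces alkylation by acyl substitution. It sets out from 1, which is heated with commercial 1-octadecanol (CCCCCCCCCCCCCCCCCCO) and catalytic p-toluenesulfonic acid in toluene at reflux with azeotropic removal of water (Fischer esterification). No alkylating agent is present and the phenol is not acylated under these conditions. No new compound is made on the way, and the route is rejoined at 3.

Step 4. The acid may promote exchange of the octadecyl ester with the alcohol cosolvent, the formaldehyde-derived electrophile may be recaptured by the electron-rich catechol ring, or the acetal cleavage may stop short. The fallback carries O3 as a benzyloxymethyl acetal, which keeps two coordinating oxygens for the metalation and is removed by neutral hydrogenolysis. It sets out from 3. Benzyl chloromethyl ether (ClCOCc1ccccc1) and iPr2NEt in CH2Cl2 should give octadecyl 3-[(benzyloxy)methoxy]benzoate F6. The magnesiation, borylation and oxidation under the conditions of step 3 would pass through octadecyl 3-[(benzyloxy)methoxy]-2-(chloromagnesio)benzoate F7 and octadecyl 3-[(benzyloxy)methoxy]-2-(dimethoxyboryl)benzoate F8 to octadecyl 3-[(benzyloxy)methoxy]-2-hydroxybenzoate F9. Hydrogenolysis (H2, 10% Pd/C, EtOAc, 25 °C) should cleave the benzyl C–O bond, the hemiformal collapses, and the route is rejoined at 9.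

**Further compounds**

F1 | step 3 | methoxymethyl 3-(methoxymethoxy)benzoate | COCOC(=O)c1cccc(OCOC)c1
F2 | step 3 | 3-(methoxymethoxy)benzoic acid | O=C(O)c1cccc(OCOC)c1
F3 | step 3 | lithium 2-lithio-3-(methoxymethoxy)benzoate | [Li]OC(=O)c1cccc(OCOC)c1[Li]
F4 | step 3 | lithium 2-(dimethoxyboryl)-3-(methoxymethoxy)benzoate | [Li]OC(=O)c1cccc(OCOC)c1B(OC)OC
F5 | step 3 | 2-hydroxy-3-(methoxymethoxy)benzoic acid | O=C(O)c1cccc(OCOC)c1O
F0 | step 1 | none | none
F6 | step 4 | octadecyl 3-[(benzyloxy)methoxy]benzoate | CCCCCCCCCCCCCCCCCCOC(=O)c1cccc(OCOCc2ccccc2)c1
F7 | step 4 | octadecyl 3-[(benzyloxy)methoxy]-2-(chloromagnesio)benzoate | CCCCCCCCCCCCCCCCCCOC(=O)c1cccc(OCOCc2ccccc2)c1[Mg]Cl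
F8 | step 4 | octadecyl 3-[(benzyloxy)methoxy]-2-(dimethoxyboryl)benzoate | CCCCCCCCCCCCCCCCCCOC(=O)c1cccc(OCOCc2ccccc2)c1B(OC)OC
F9 | step 4 | octadecyl 3-[(benzyloxy)methoxy]-2-hydroxybenzoate | CCCCCCCCCCCCCCCCCCOC(=O)c1cccc(OCOCc2ccccc2)c1O
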